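In each of these closed flasks, the fraction of starting material turned into target and the fraction left, free or bound, add up to one, so each reading of target is also a reading of what remains.

the same everywhere: coupling partner 0.0550 M; free catalyst 2.50 × 10⁻⁴ M

| run | starting material | time |
|---|---|---|
| winter | 0.0500 M |  |
| summer | 0.100 M |  |
| noon | 0.0500 M | 40 min |

| run | time / min | [target] / M |
|---|---|---|
| winter run | 2.0 | 0.00902 |
| winter run | 4.0 | 0.01673 |
| winter run | 6.0 | 0.02256 |
| winter run | 8.0 | 0.02731 |
| winter run | 10 | 0.03125 |
| winter run | 12 | 0.03401 |
| winter run | 14 | 0.03687 |
| winter run | 16 | 0.03874 |
| summer run | 2.0 | 0.01172 |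
| summer run | 4.0 | 0.02171 |
| summer run | 6.0 | 0.02982 |
| summer run | 8.0 | 0.03610 |
| summer run | 10 | 0.04171 |
| summer run | 12 | 0.04510 |
| summer run | 14 | 0.04825 |
| summer run | 16 | 0.05044 |

(each reading ± 2 × 10⁻⁴ M)

- Overall: starting material + coupling partner -> target, with free catalyst as catalyst.
- Constant volume, constant temperature.
- The analysis sees a species whether free or bound.
- "The second partner" is coupling partner.
- An order is taken over about fifteen percent of the charge, up and down.

- apparent order in [starting material] of the starting rate, round the charge of the winter run (the rate where two percent of its starting material have turned into target) (one fixed amount of target, the same in the runs compared)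
- target in the noon run at 40 min, as a share of the starting material charged

With 22.5% of its charge left at 16 min, the winter run has 0.0932 min⁻¹ as its mean loss constant: the logarithm of one over the fraction left, divided by the time. This replaces the curve by one first-order decay. The noon flask has the charge of the winter run, and holding that constant to 40 min would give 97.6%.

The error of that mean shows in the winter run's two halves, which read 0.0988 min⁻¹ and then 0.0876 min⁻¹, so the constant is falling. Continuing that fall by the same factor 0.887 per half gives this reckoning's own figure for the noon flask, 95.7%.

The forecast gives an order of 0.43 and a lower yield, 93.5%, adding: “Catalyst death cannot be excluded”.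

The simulation gives an order of 0.43 and 93.5% in the noon flask.

    free catalyst + starting material → catalyst-substrate complex (1026 M⁻¹ min⁻¹)
    catalyst-substrate complex + coupling partner → loaded catalyst (1182 M⁻¹ min⁻¹)
    loaded catalyst → target + free catalyst (53.82 min⁻¹)
    free catalyst → spent catalyst (0.08280 min⁻¹)
    starting material + coupling partner → target (0.1458 M⁻¹ min⁻¹)

Over 40 min, the noon flask's mean loss constant comes to 0.0684 min⁻¹, below the 0.0932 min⁻¹ of the winter run's first 16 min. The main reason that target in the noon flask stands at 93.5% and not nearer the whole charge is the passing of free catalyst into spent catalyst. The same flask with that step taken away reaches 99.9%, and its mean loss constant over 40 min is 0.184 min⁻¹.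

Readings and results were generated by integration for substances that don't exist; noise was put on by code.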